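**Early readings.** At early times the eta run already holds 17.6% of G at 1.33 min, and the reading falls to 0% at 15.0 min, so in that run G is a stage on the way and not an end point.

in all of them: L 0.0152 M; Q 0.0192 M

| flask | X | remark | time |
|---|---|---|---|
| eta | 0.0080 M | run made earlier |  |
| flask | 0.016 M |  | 50 min |

eta run (percent of the X charged): time / min: G / % = 1.33: 17.6; 2.00: 14.7; 3.00: 10.1; 5.00: 6.6; 10.0: 0.5; 15.0: 0

(readings scatter by 1 percentage point)

- a reading or a percentage of G counts all its forms, free or not

- time, not beyond 50 min, at which the flask holds most G
- the amount of G, in percent of the X charged, at that time

**The ledger.** This reckoning, which is my own, counts what is left. It supposes that each X ends in a product made by consuming one mole of Q, a supposition that the eta run does not prove. The entry that matters is then the cover, the [Q] charged per [X] charged: 1.20 in this flask. A cover above one makes X the limiting reagent against Q, so the books of this flask close with a fraction 16.7% of the Q charge unused. L stands at 0.950 per X, so the ledger of this flask must also show whether L is consumed or returned. The cover speaks of the end of the run and not of the peak. The eta readings fall from the first one on, so this reckoning places the maximum of the flask early, near 1.33 min or before it.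

**The forecast.** The forecast gives 1.5 min and 21%, and adds that “G may linger afterwards rather than vanish”.

**The result.** The flask reaches its maximum at 0.893 min with 17.3% of G, and at 50.0 min it holds 0.0164% of G, with L back at >99.9% of its charge.

    X ⇌ E (K = 0.180, k = 0.0140 /s)
    L + G ⇌ D, settled at all times (K = 36.0 /M)
    Q + E → Z (k = 9.90 /M/s)
    L + E ⇌ G (K = 310 /M, k = 120 /M/s)

Q in the flask ends at 17% of its charge, against the 16.7% of the ledger. A neighbouring flask, the same but charged with 0.0077 M of Q, has a cover of 0.481, below one. At 50.0 min, that neighbouring flask holds 0% of its Q and, in percent of the X charged, 21.5% of G and 48.1% of Z.

The numbers in the tables were generated by integration on assumed constants; scatter was added.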